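**Retrosynthetic overview**
1. Target ⇐ C2 oxidation (Rubottom, then Dess–Martin) of the 3-oxo-4(18)-ene acid 27 ⇐ Mannich methylenation at C4 and cuprate methylation at C5 of the 7β-acetoxy-4-en-3-one 22.
2. The 7β-oxygen comes from the 4,6-dienone (epoxidation, reductive opening); the (E)-enoate comes from a C13 methyl ketone by Horner–Wadsworth–Emmons olefination.
3. Key disconnection C10–C1 (then C4–C5): intermolecular Mukaiyama–Michael addition of the ring B silyl enol ether 10 to methyl vinyl ketone, followed by aldol condensation (Robinson annulation).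
4. Ring B: 10 by anti conjugate addition of the C11–C13 chain to (R)-3,4-dimethylcyclohexenone, itself from propanal and methyl vinyl ketone (organocatalytic Michael addition, aldol condensation).
5. Ring order: ring B first (steps 1–5), ring A second (steps 6–7); stereocentres are set in the order C8 → C9 → C10 → C7 → C5.

Convention (one line): clerodane numbering throughout; β is the face of the decalin that carries the C5 methyl (C19), α the opposite face; "cis-clerodane" means 5β-Me/10β-H, and every bicyclic compound has 8α-Me, 9α-Me (C20) and the C11 chain β.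

**Step 1**
Reactants: 1 propanal; 2 but-3-en-2-one
Product: 3 (R)-2-methyl-5-oxohexanal
Conditions: (S)-α,α-diphenylprolinol trimethylsilyl ether (5 mol%), ethyl 3,4-dihydroxybenzoate (20 mol%), neat, 4 °C
Reagents that add atoms: none
Why: Enamine-catalysed asymmetric Michael addition; the bulky silyloxy-diphenylmethyl group shields one face of the E-enamine of propanal, so the enone adds to the open face and sets C8 as R (about 95% ee expected).

**Step 2**
Reactants: 3 (R)-2-methyl-5-oxohexanal
Product: 5 (R)-4-methylcyclohex-2-en-1-one, via cyclic aldol 4 (not isolated)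
Conditions: LiOH·H2O (0.1 equiv), iPrOH, 23 °C
Reagents that add atoms: none
Why: Intramolecular aldol condensation, in which only the methyl-ketone enolate attacking the aldehyde gives a six-membered ring; mild base at room temperature keeps epimerisation of the α-stereocentre slow (ee checked here).

**Step 3**
Reactants: 5 (R)-4-methylcyclohex-2-en-1-one
Product: 6 trimethylsilyl enol ether of trans-3,4-dimethylcyclohexanone (4R; 1-silyloxy-1-ene)
Conditions: MeMgBr, CuBr·SMe2 (5 mol%), TMSCl, HMPA, THF, −78 °C; Et3N, pentane work-up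
Reagents that add atoms: methylmagnesium bromide (C[Mg]Br); chlorotrimethylsilane (C[Si](C)(C)Cl)
Why: Copper-catalysed conjugate addition with silyl trapping gives the enol ether regiospecifically on the C10 side; the methyl adds anti to the C8 methyl, but this new centre is removed in step 4.

**Step 4**
Reactants: 6 trimethylsilyl enol ether of trans-3,4-dimethylcyclohexanone
Product: 7 (R)-3,4-dimethylcyclohex-2-en-1-one
Conditions: Pd(OAc)2 (10 mol%), O2 (1 atm), DMSO, 25 °C
Reagents that add atoms: none
Why: Saegusa–Ito oxidation; the palladium enolate can only undergo β-hydride elimination toward C9, the zerovalent palladium is reoxidised by O2, and C8 is not touched.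

**Step 5**
Reactants: 7 (R)-3,4-dimethylcyclohex-2-en-1-one; 8 2-(2-bromoethyl)-2-methyl-1,3-dioxolane
Product: 10 1-trimethylsilyloxy-3,4-dimethyl-3-[2-(2-methyl-1,3-dioxolan-2-yl)ethyl]cyclohex-1-ene (4R; chain anti to the 4-methyl), via Grignard reagent 9 (not isolated)
Conditions: 8, Mg, THF, 25 °C; then 7, CuBr·SMe2 (10 mol%), TMSCl, HMPA, THF, −78 → −40 °C
Reagents that add atoms: magnesium ([Mg]); chlorotrimethylsilane (C[Si](C)(C)Cl)
Why: Copper-catalysed conjugate addition to a 4-substituted cyclohexenone proceeds by axial attack anti to the pseudoaxial C8 methyl, so the C9 quaternary centre forms with the chain trans to C17 and C20 cis to C17 (about 9:1 expected); silyl trapping fixes the enol ether toward C10.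

**Step 6**
Reactants: 10 silyl enol ether from step 5; 2 but-3-en-2-one
Product: 11 2-(3-oxobutyl)-3,4-dimethyl-3-[2-(2-methyl-1,3-dioxolan-2-yl)ethyl]cyclohexanone (C10 epimers)
Conditions: BF3·OEt2, iPrOH, CH2Cl2, −78 °C
Reagents that add atoms: none
Why: Mukaiyama–Michael addition; the Lewis acid activates the enone and the regiodefined enol ether can react only through C10, giving the 1,5-diketone without base-induced polymerisation or premature aldol reaction (C10 is fixed in step 7).

**Step 7**
Reactants: 11 1,5-diketone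
Product: 13 13,13-ethylenedioxy-14,15,18,19-tetranorclerod-4-en-3-one (8α-Me; 9α-Me; 10β-H), via bicyclic ketol 12 (not isolated)
Conditions: NaOMe (0.5 equiv), MeOH, 65 °C
Reagents that add atoms: none
Why: Aldol condensation closes ring A (Robinson annulation); C10 is γ to the new enone and equilibrates under methoxide toward the isomer in which only C20 is axial on ring B, i.e. H10 β and cis to the C11 chain (about 4:1 or better expected; the minor epimer is separated and re-equilibrated).

**Step 8**
Reactants: 13 octalone ketal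
Product: 14 14,15,18,19-tetranorclerod-4-ene-3,13-dione
Conditions: 1 M HCl, THF, 25 °C
Reagents that add atoms: water (O)
Why: Acid-catalysed ketal hydrolysis; the enone and the stereocentres are inert.

**Step 9**
Reactants: 14 enone methyl ketone; 15 tert-butyl 2-(diethoxyphosphoryl)acetate
Product: 17 tert-butyl (13E)-3-oxo-18,19-dinorcleroda-4,13-dien-15-oate, via phosphonate carbanion 16 (not isolated)
Conditions: 15, NaH, THF, 0 °C; then 14, 0 → 50 °C
Reagents that add atoms: sodium hydride ([Na+].[H-])
Why: Horner–Wadsworth–Emmons olefination; the stabilised carbanion olefinates the unhindered methyl ketone and not the less electrophilic conjugated ring carbonyl, giving mainly the E-enoate (about 5:1, separated by chromatography).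

**Step 10**
Reactants: 17 enone ester
Product: 18 tert-butyl (13E)-3-oxo-18,19-dinorcleroda-4,6,13-trien-15-oate
Conditions: chloranil, tBuOH, 80 °C
Reagents that add atoms: none
Why: Quinone dehydrogenation of a 4-en-3-one through its 3,5-dienol (hydride abstraction at C7) gives the linear 4,6-dienone, as is done with 10-H (19-nor-type) enones; chloranil does not attack C1–C2, so ring A is not aromatised.

**Step 11**
Reactants: 18 4,6-dienone
Product: 19 tert-butyl (13E)-6β,7β-epoxy-3-oxo-18,19-dinorcleroda-4,13-dien-15-oate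
Conditions: 3-chloroperbenzoic acid, CH2Cl2, 25 °C
Reagents that add atoms: 3-chloroperbenzoic acid (O=C(OO)c1cccc(Cl)c1)
Why: Prilezhaev epoxidation of the more electron-rich γ,δ-alkene (the enoate alkene is inert); the peracid approaches the β face because the axial C20 methyl on C9 is syn-axial to C7 on the α face, which sets C7.

**Step 12**
Reactants: 19 γ,δ-epoxy enone
Product: 21 tert-butyl (13E)-7β-hydroxy-3-oxo-18,19-dinorcleroda-4,13-dien-15-oate, via deconjugated enone 20 (not isolated)
Conditions: SmI2 (2.2 equiv), MeOH, THF, −78 °C; then 1,8-diazabicyclo[5.4.0]undec-7-ene (cat.), 25 °C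
Reagents that add atoms: none
Why: Single-electron reductive opening of the vinylogous epoxy ketone cleaves only the allylic C6–O bond, so the C7–O bond keeps its β configuration; the amidine then reconjugates the 5-ene to the 4-ene and, with the 7β-oxygen equatorial, holds C10 at 10β-H.

**Step 13**
Reactants: 21 hydroxy enone
Product: 22 tert-butyl (13E)-7β-acetoxy-3-oxo-18,19-dinorcleroda-4,13-dien-15-oate
Conditions: Ac2O, 4-(dimethylamino)pyridine (cat.), pyridine, 25 °C
Reagents that add atoms: acetic anhydride (CC(=O)OC(C)=O)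
Why: Nucleophile-catalysed acylation of the equatorial secondary alcohol; no stereocentre is affected.

**Step 14**
Reactants: 22 acetoxy enone
Product: 23 tert-butyl (13E)-7β-acetoxy-3-trimethylsilyloxy-18-nor-cis-cleroda-3,13-dien-15-oate
Conditions: MeLi, CuI, THF, −30 °C (Me2CuLi); then 22, TMSCl, Et3N, −78 → −30 °C
Reagents that add atoms: methyllithium ([Li]C); chlorotrimethylsilane (C[Si](C)(C)Cl)
Why: Gilman cuprate conjugate addition with silyl trapping; attack at C5 from the α face would place the new methyl 1,3-diaxial to C20, so the methyl enters on the β face cis to H10 (cis-decalin, as usual for cuprates and octalones), and the enol ether is fixed at C3–C4; the β,β-disubstituted enoate and the acetate do not react at this temperature.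

**Step 15**
Reactants: 23 silyl enol ether
Product: 24 tert-butyl (13E)-7β-acetoxy-18-dimethylamino-3-oxo-cis-clerod-13-en-15-oate (C4 epimers)
Conditions: CH2=NMe2+ Cl−, CH2Cl2, 25 °C; aq. NaHCO3 work-up
Reagents that add atoms: N,N-dimethylmethyleneiminium chloride (C=[N+](C)C.[Cl-])
Why: Mannich reaction of the regiodefined silyl enol ether with a preformed iminium salt forms the C4–C18 bond at C4 only; the C4 configuration is irrelevant because it is lost in step 16.

**Step 16**
Reactants: 24 Mannich base
Product: 26 tert-butyl (13E)-7β-acetoxy-3-oxo-cis-cleroda-4(18),13-dien-15-oate, via ammonium iodide 25 (not isolated)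
Conditions: MeI, CH2Cl2, 25 °C; then aq. NaHCO3, 25 °C
Reagents that add atoms: iodomethane (CI)
Why: N-methylation followed by E1cB (Hofmann-type) elimination of the β-ammonium ketone; C4–H is the only hydrogen available, so only the exocyclic methylene enone can form.

**Step 17**
Reactants: 26 tert-butyl ester
Product: 27 (13E)-7β-acetoxy-3-oxo-cis-cleroda-4(18),13-dien-15-oic acid
Conditions: CF3CO2H, CH2Cl2, 0 °C
Reagents that add atoms: none
Why: Acidolysis of the tert-butyl ester by loss of isobutene; the acetate, the enone and the E-alkene are stable to brief cold acid.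

**Step 18**
Reactants: 27 enone acid
Product: 30 (13E)-7β-acetoxy-2-hydroxy-3-oxo-cis-cleroda-4(18),13-dien-15-oic acid (C2 epimers), via bis-silyl dienol ether 28 (not isolated), via silyloxy ketone 29 (not isolated)
Conditions: TMSOTf (2.5 equiv), Et3N, CH2Cl2, 0 °C; 3-chloroperbenzoic acid, −20 °C; then 1 M HCl/THF
Reagents that add atoms: trimethylsilyl triflate (C[Si](C)(C)OS(=O)(=O)C(F)(F)F); 3-chloroperbenzoic acid (O=C(OO)c1cccc(Cl)c1)
Why: Rubottom oxidation; soft enolisation can only go toward C2 (C4 is sp2, C5 quaternary), the peracid epoxidises the electron-rich silyl enol ether rather than the conjugated methylene or the enoate, and 1,4-silyl shift with hydrolysis gives the acyloin (its C2 configuration is removed in step 19).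

**Step 19**
Reactants: 30 acyloin acid
Product: 32 (13E)-7β-acetoxy-2-hydroxy-3-oxo-cis-cleroda-1,4(18),13-trien-15-oic acid (5S,7S,8S,9R,10R; the target), via 2,3-diketone 31 (not isolated)
Conditions: Dess–Martin periodinane, CH2Cl2, 25 °C
Reagents that add atoms: none
Why: Dess–Martin oxidation of the acyloin to the 1,2-diketone, which can enolise only toward C1 and gives the conjugated diosphenol; the neutral conditions leave C10, the acetate and the exocyclic methylene untouched.

**Compound list**
1 | propanal | CCC=O | starting material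
2 | but-3-en-2-one (methyl vinyl ketone) | CC(=O)C=C | starting material
3 | (R)-2-methyl-5-oxohexanal | O=C[C@H](C)CCC(C)=O | intermediate
4 | (4R)-3-hydroxy-4-methylcyclohexanone (cyclic aldol; C3 epimers) | O=C1CC(O)[C@H](C)CC1 | intermediate (not isolated)
5 | (R)-4-methylcyclohex-2-en-1-one | O=C1C=C[C@H](C)CC1 | intermediate
6 | trimethylsilyl enol ether of trans-3,4-dimethylcyclohexanone (4R) | C[Si](C)(C)OC1=C[C@@H](C)[C@H](C)CC1 | intermediate
7 | (R)-3,4-dimethylcyclohex-2-en-1-one | O=C1C=C(C)[C@H](C)CC1 | intermediate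
8 | 2-(2-bromoethyl)-2-methyl-1,3-dioxolane | CC1(CCBr)OCCO1 | starting material
9 | bromo[2-(2-methyl-1,3-dioxolan-2-yl)ethyl]magnesium | CC1(CC[Mg]Br)OCCO1 | intermediate (not isolated)
10 | 1-trimethylsilyloxy-3,4-dimethyl-3-[2-(2-methyl-1,3-dioxolan-2-yl)ethyl]cyclohex-1-ene (4R; 3-Me cis to 4-Me) | C[Si](C)(C)OC1=C[C@@](C)(CCC2(C)OCCO2)[C@H](C)CC1 | intermediate
11 | 2-(3-oxobutyl)-3,4-dimethyl-3-[2-(2-methyl-1,3-dioxolan-2-yl)ethyl]cyclohexanone (C2 epimers) | O=C1C(CCC(C)=O)[C@@](C)(CCC2(C)OCCO2)[C@H](C)CC1 | intermediate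
12 | 5-hydroxy-13,13-ethylenedioxy-14,15,18,19-tetranorclerodan-3-one (bicyclic ketol; C5/C10 epimers) | O=C1CCC2[C@@](C)(CCC3(C)OCCO3)[C@H](C)CCC2(O)C1 | intermediate (not isolated)
13 | 13,13-ethylenedioxy-14,15,18,19-tetranorclerod-4-en-3-one (10β-H) | O=C1CC[C@@H]2[C@@](C)(CCC3(C)OCCO3)[C@H](C)CCC2=C1 | intermediate
14 | 14,15,18,19-tetranorclerod-4-ene-3,13-dione | O=C1CC[C@@H]2[C@@](C)(CCC(C)=O)[C@H](C)CCC2=C1 | intermediate
15 | tert-butyl 2-(diethoxyphosphoryl)acetate | CCOP(=O)(CC(=O)OC(C)(C)C)OCC | starting material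
16 | sodium salt of the carbanion of 15 | [Na+].CCOP(=O)([CH-]C(=O)OC(C)(C)C)OCC | intermediate (not isolated)
17 | tert-butyl (13E)-3-oxo-18,19-dinorcleroda-4,13-dien-15-oate | O=C1CC[C@@H]2[C@@](C)(CC/C(C)=C/C(=O)OC(C)(C)C)[C@H](C)CCC2=C1 | intermediate
18 | tert-butyl (13E)-3-oxo-18,19-dinorcleroda-4,6,13-trien-15-oate | O=C1CC[C@@H]2[C@@](C)(CC/C(C)=C/C(=O)OC(C)(C)C)[C@H](C)C=CC2=C1 | intermediate
19 | tert-butyl (13E)-6β,7β-epoxy-3-oxo-18,19-dinorcleroda-4,13-dien-15-oate | O=C1CC[C@@H]2[C@@](C)(CC/C(C)=C/C(=O)OC(C)(C)C)[C@H](C)[C@H]3O[C@H]3C2=C1 | intermediate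
20 | tert-butyl (13E)-7β-hydroxy-3-oxo-18,19-dinorcleroda-5,13-dien-15-oate | O=C1CC[C@@H]2[C@@](C)(CC/C(C)=C/C(=O)OC(C)(C)C)[C@H](C)[C@@H](O)C=C2C1 | intermediate (not isolated)
21 | tert-butyl (13E)-7β-hydroxy-3-oxo-18,19-dinorcleroda-4,13-dien-15-oate | O=C1CC[C@@H]2[C@@](C)(CC/C(C)=C/C(=O)OC(C)(C)C)[C@H](C)[C@@H](O)CC2=C1 | intermediate
22 | tert-butyl (13E)-7β-acetoxy-3-oxo-18,19-dinorcleroda-4,13-dien-15-oate | O=C1CC[C@@H]2[C@@](C)(CC/C(C)=C/C(=O)OC(C)(C)C)[C@H](C)[C@@H](OC(C)=O)CC2=C1 | intermediate
23 | tert-butyl (13E)-7β-acetoxy-3-trimethylsilyloxy-18-nor-cis-cleroda-3,13-dien-15-oate | C1=C(O[Si](C)(C)C)CC[C@@H]2[C@@](C)(CC/C(C)=C/C(=O)OC(C)(C)C)[C@H](C)[C@@H](OC(C)=O)C[C@]12C | intermediate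
24 | tert-butyl (13E)-7β-acetoxy-18-dimethylamino-3-oxo-cis-clerod-13-en-15-oate (C4 epimers) | CN(C)CC1C(=O)CC[C@@H]2[C@@](C)(CC/C(C)=C/C(=O)OC(C)(C)C)[C@H](C)[C@@H](OC(C)=O)C[C@]12C | intermediate
25 | 18-trimethylammonio analogue of 24, iodide | C[N+](C)(C)CC1C(=O)CC[C@@H]2[C@@](C)(CC/C(C)=C/C(=O)OC(C)(C)C)[C@H](C)[C@@H](OC(C)=O)C[C@]12C.[I-] | intermediate (not isolated)
26 | tert-butyl (13E)-7β-acetoxy-3-oxo-cis-cleroda-4(18),13-dien-15-oate | C=C1C(=O)CC[C@@H]2[C@@](C)(CC/C(C)=C/C(=O)OC(C)(C)C)[C@H](C)[C@@H](OC(C)=O)C[C@]12C | intermediate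
27 | (13E)-7β-acetoxy-3-oxo-cis-cleroda-4(18),13-dien-15-oic acid | C=C1C(=O)CC[C@@H]2[C@@](C)(CC/C(C)=C/C(=O)O)[C@H](C)[C@@H](OC(C)=O)C[C@]12C | intermediate
28 | trimethylsilyl (13E)-7β-acetoxy-3-trimethylsilyloxy-cis-cleroda-2,4(18),13-trien-15-oate | C=C1C(O[Si](C)(C)C)=CC[C@@H]2[C@@](C)(CC/C(C)=C/C(=O)O[Si](C)(C)C)[C@H](C)[C@@H](OC(C)=O)C[C@]12C | intermediate (not isolated)
29 | trimethylsilyl (13E)-7β-acetoxy-3-oxo-2-trimethylsilyloxy-cis-cleroda-4(18),13-dien-15-oate (C2 epimers) | C=C1C(=O)C(O[Si](C)(C)C)C[C@@H]2[C@@](C)(CC/C(C)=C/C(=O)O[Si](C)(C)C)[C@H](C)[C@@H](OC(C)=O)C[C@]12C | intermediate (not isolated)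
30 | (13E)-7β-acetoxy-2-hydroxy-3-oxo-cis-cleroda-4(18),13-dien-15-oic acid (C2 epimers) | C=C1C(=O)C(O)C[C@@H]2[C@@](C)(CC/C(C)=C/C(=O)O)[C@H](C)[C@@H](OC(C)=O)C[C@]12C | intermediate
31 | (13E)-7β-acetoxy-2,3-dioxo-cis-cleroda-4(18),13-dien-15-oic acid | C=C1C(=O)C(=O)C[C@@H]2[C@@](C)(CC/C(C)=C/C(=O)O)[C@H](C)[C@@H](OC(C)=O)C[C@]12C | intermediate (not isolated)
32 | (13E)-7β-acetoxy-2-hydroxy-3-oxo-cis-cleroda-1,4(18),13-trien-15-oic acid (5S,7S,8S,9R,10R) | C=C1C(=O)C(O)=C[C@@H]2[C@@](C)(CC/C(C)=C/C(=O)O)[C@H](C)[C@@H](OC(C)=O)C[C@]12C | target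

**Step count and risks**
Total step count: 19. Longest linear sequence: 19 steps (1 → 32); 8, 15 and the second portion of 2 are purchased and enter directly.

The three steps most likely to fail:

Step 6 (Mukaiyama–Michael addition at the C10 carbon next to the quaternary C9, with a Lewis acid in the presence of a dioxolane). The fallback sets out from 10 and returns at 13. 10 is cleaved with MeLi (THF, 0 °C) to the regiodefined lithium enolate F1. F1 is added at −78 °C to 3-(trimethylsilyl)but-3-en-2-one, whose α-silyl group stabilises the adduct anion and stops polymerisation, giving the α-silyl diketone F2. NaOMe in MeOH at 65 °C then removes the C-silyl group and effects the aldol condensation in one flask to give 13. This replaces the Lewis-acid addition of a neutral enol ether by an anionic Michael addition under basic, ketal-safe conditions.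

Step 11 (slow, possibly unselective epoxidation of the electron-poor dienone, which also carries the reduction in step 12). The fallback sets out from 18 and returns at 21. Copper-catalysed 1,6-conjugate borylation (bis(pinacolato)diboron, CuCl, NaOtBu, 1,2-bis(diphenylphosphino)benzene, MeOH, THF, 25 °C) adds boron at C7 from the same open β face, because C5 is fully substituted and 1,4-addition is disfavoured, giving the 7β-boryl enone F3. Oxidation with NaBO3·4H2O (THF/H2O, retention at C7) and the same amidine reconjugation gives 21 without passing through 19 and 20.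

Step 18 (Rubottom oxidation on the sensitive α-methylene ketone carrying a free acid). The fallback sets out from 27 and returns at 32. Acid-mediated α-nitrosation with isopentyl nitrite and TMSCl (CH2Cl2, −20 °C) at C2, the only enolisable position, gives the 2-hydroxyimino ketone F4. Transoximation with aqueous glyoxylic acid at 25 °C releases the 2,3-diketone 31, which enolises to 32. This avoids both the silyl dienol ether and the peracid.

**Further compounds**
F1 | step 6 | lithium enolate of 3,4-dimethyl-3-[2-(2-methyl-1,3-dioxolan-2-yl)ethyl]cyclohexanone (enolate toward C10) | [Li+].[O-]C1=C[C@@](C)(CCC2(C)OCCO2)[C@H](C)CC1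
F2 | step 6 | 2-[3-oxo-2-(trimethylsilyl)butyl]-3,4-dimethyl-3-[2-(2-methyl-1,3-dioxolan-2-yl)ethyl]cyclohexanone (α-silyl diketone) | O=C1C(CCC([Si](C)(C)C)C(C)=O)[C@@](C)(CCC2(C)OCCO2)[C@H](C)CC1
F3 | step 11 | tert-butyl (13E)-3-oxo-7β-(4,4,5,5-tetramethyl-1,3,2-dioxaborolan-2-yl)-18,19-dinorcleroda-4,13-dien-15-oate | O=C1CC[C@@H]2[C@@](C)(CC/C(C)=C/C(=O)OC(C)(C)C)[C@H](C)[C@@H](B3OC(C)(C)C(C)(C)O3)CC2=C1
F4 | step 18 | (13E)-7β-acetoxy-2-hydroxyimino-3-oxo-cis-cleroda-4(18),13-dien-15-oic acid | C=C1C(=O)C(=NO)C[C@@H]2[C@@](C)(CC/C(C)=C/C(=O)O)[C@H](C)[C@@H](OC(C)=O)C[C@]12C
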